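**Retrosynthetic overview**
1. Enone C=C: Claisen–Schmidt condensation of a ring-A methyl ketone with 4-hydroxybenzaldehyde, done last; the two silyl ethers fall off in the same pot.
2. C3–OH: axial hydride delivery to an oxan-3-one (gives 3,4-trans and 2,3-cis).
3. Key disconnection, C4–aryl: enolonium (trivalent-iodine enolate, an umpoled enolate) of the oxan-3-one plus the C–H carbon between the two hydroxyls of 2,4-dihydroxy-6-methoxyacetophenone.
4. The enolonium comes from a 2,6-trans pyranone enone by 1,4-hydrosilylation; the C6 side chain is put on by organozinc addition to an Achmatowicz-derived oxocarbenium ion.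
5. Ring order: all benzene rings are bought; the oxane is the only ring made, by Achmatowicz ring expansion of an (S)-aryl furyl carbinol from catalytic asymmetric aryl transfer to furfural.

Assumption: the SMILES is taken as drawn, i.e. (2S,3S,4S,6S) on the oxane ring and an E enone, and tert-butyl[4-(2-bromoethyl)phenoxy]dimethylsilane is taken as a catalogue compound.

Abbreviation used in names: Ar* = 4-[(tert-butyldimethylsilyl)oxy]phenyl. Oxane numbering: O1, C2 (aryl), C3 (O), C4 (ring-A aryl), C5, C6 (side chain).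

**Step 1**
Reactants: 1 furfural (furan-2-carbaldehyde); 2 [4-(tert-butyldimethylsilyloxy)phenyl]boronic acid
Product: 5 (2S)-2-Ar*-6-hydroxy-2H-pyran-3(6H)-one (both C6 anomers), via arylethylzinc 3 (not isolated), via (S)-carbinol 4 (not isolated)
Conditions: 2, Et2Zn, PhMe, 60 °C; then (2S)-(−)-3-exo-morpholinoisoborneol [(−)-MIB, 10 mol%], 1, PhMe, 0 °C; then THF/H2O, NaHCO3, NaOAc, NBS, 0 °C
Reagents that add atoms: water, O
Why: Boron-to-zinc exchange gives an arylzinc that the amino-alkoxide zinc catalyst delivers to the Si face of furfural (catalytic asymmetric aryl transfer, the facial sense (−)-MIB shows with dialkylzincs), setting the (S)-carbinol carbon that becomes C2, and buffered NBS/water then effects the Achmatowicz oxidative ring expansion without touching that centre.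

**Step 2**
Reactants: 5 (2S)-2-Ar*-6-hydroxy-2H-pyran-3(6H)-one
Product: 6 (2S)-2-Ar*-3-oxo-3,6-dihydro-2H-pyran-6-yl acetate (both C6 anomers)
Conditions: Ac2O, pyridine, DMAP (5 mol%), CH2Cl2, −20 °C
Reagents that add atoms: acetic anhydride, CC(=O)OC(C)=O
Why: O-Acetylation of the lactol makes C6–O a leaving group for oxocarbenium formation (anomeric acetate for Kishi-type C-glycosylation); brief cold exposure to the weak base avoids enolisation at C2, and the anomer ratio does not matter because C6 is ionised next.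

**Step 3**
Reactants: 6 (2S)-2-Ar*-3-oxo-3,6-dihydro-2H-pyran-6-yl acetate; 7 tert-butyl[4-(2-bromoethyl)phenoxy]dimethylsilane
Product: 10 (2S,6S)-2-Ar*-6-(2-Ar*-ethyl)-2H-pyran-3(6H)-one (2,6-trans), via alkylmagnesium bromide 8 (not isolated), via dialkylzinc 9 (not isolated)
Conditions: 7, Mg, Et2O, rt; ZnCl2 (0.5 equiv), Et2O, 0 °C; then 6, TMSOTf, CH2Cl2, −78 to −40 °C
Reagents that add atoms: none
Why: TMSOTf ionises the acetate to the conjugated oxocarbenium ion, which the dialkylzinc (inert to the ketone and to the s-trans-locked enone) attacks at C6 on the face opposite the C2 aryl group (Kishi/Ferrier-type C-glycosylation with an organozinc), fixing the 2,6-trans relationship (6S), while the C3 carbonyl suppresses ionisation at benzylic C2.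

**Step 4**
Reactants: 10 (2S,6S)-2-Ar*-6-(2-Ar*-ethyl)-2H-pyran-3(6H)-one; 11 1-(2,4-dihydroxy-6-methoxyphenyl)ethan-1-one
Product: 14 (2S,4S,6S)-4-(3-acetyl-2,6-dihydroxy-4-methoxyphenyl)-2-Ar*-6-(2-Ar*-ethyl)oxan-3-one, via silyl enol ether 12 (not isolated), via enolonium 13 (not isolated)
Conditions: RhCl(PPh3)3 (1 mol%), Et3SiH, PhMe, 50 °C; evaporate; PhI(OAc)2, BF3·OEt2, CH2Cl2, −78 °C, 10 min; then 11, MeCN/CH2Cl2, −78 to −40 °C; NaHCO3 quench at −78 °C
Reagents that add atoms: none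
Why: Proposed new method: monovalent-rhodium-catalysed 1,4-hydrosilylation gives the C3=C4 silyl enol ether regiospecifically and without base, PhI(OAc)2/BF3·OEt2 converts it into a trivalent-iodine enolate (enolonium, the umpoled enolate known to be intercepted by indoles, pyrroles, allylsilanes and enol silanes), and arene 11 attacks the now electrophilic C4 in a Friedel–Crafts-type step with loss of iodobenzene, joining two normally nucleophilic carbons; the arene should react at the carbon between its two hydroxyls (the other free position is buttressed by the methoxy methyl, which the acetyl group forces towards it), and C4 should be attacked on the face opposite the pseudo-axial C2 aryl group, giving the 4-aryl group trans to the C2 aryl and cis to the C6 chain (4S, equatorial).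

**Step 5**
Reactants: 14 (2S,4S,6S)-4-(3-acetyl-2,6-dihydroxy-4-methoxyphenyl)-2-Ar*-6-(2-Ar*-ethyl)oxan-3-one
Product: 15 1-{2,4-dihydroxy-3-[(2S,3S,4S,6S)-3-hydroxy-2-Ar*-6-(2-Ar*-ethyl)oxan-4-yl]-6-methoxyphenyl}ethan-1-one
Conditions: NaBH4, CeCl3·7H2O, MeOH/THF, −78 °C
Reagents that add atoms: none
Why: Luche reduction: hydride adds axially to C3 from the face opposite the axial C2 aryl group, giving the equatorial (3S) alcohol cis to the C2 aryl and trans to the C4 aryl faster than either α-centre can enolise, while the hydrogen-bonded, electron-rich aryl methyl ketone is left alone.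

**Step 6**
Reactants: 15 1-{2,4-dihydroxy-3-[(2S,3S,4S,6S)-3-hydroxy-2-Ar*-6-(2-Ar*-ethyl)oxan-4-yl]-6-methoxyphenyl}ethan-1-one; 16 4-hydroxybenzaldehyde
Product: 18 (2E)-1-{2,4-dihydroxy-3-[(2S,3S,4S,6S)-3-hydroxy-2-(4-hydroxyphenyl)-6-[2-(4-hydroxyphenyl)ethyl]oxan-4-yl]-6-methoxyphenyl}-3-(4-hydroxyphenyl)prop-2-en-1-one (CNP0310862.1), via desilylated ketone 17 (not isolated)
Conditions: KOH (50% aq), EtOH, 0 °C to rt, 48 h; then aq citric acid to pH 5, 0 °C
Reagents that add atoms: none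
Why: Claisen–Schmidt condensation: hydroxide cleaves the two aryl silyl ethers, the methyl ketone enolate adds to the aldehyde and E1cB dehydration gives the conjugated (E)-enone (thermodynamic geometry) without creating or disturbing a stereocentre.

**Compound list**
1 | furfural (furan-2-carbaldehyde) | O=Cc1ccco1 | starting material
2 | [4-(tert-butyldimethylsilyloxy)phenyl]boronic acid | CC(C)(C)[Si](C)(C)Oc1ccc(B(O)O)cc1 | starting material
3 | ethyl[4-(tert-butyldimethylsilyloxy)phenyl]zinc | CC[Zn]c1ccc(O[Si](C)(C)C(C)(C)C)cc1 | intermediate (not isolated)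
4 | (S)-[4-(tert-butyldimethylsilyloxy)phenyl](furan-2-yl)methanol | O[C@H](c1ccco1)c1ccc(O[Si](C)(C)C(C)(C)C)cc1 | intermediate (not isolated)
5 | (2S)-2-Ar*-6-hydroxy-2H-pyran-3(6H)-one, both C6 anomers | OC1C=CC(=O)[C@H](c2ccc(O[Si](C)(C)C(C)(C)C)cc2)O1 | intermediate
6 | (2S)-2-Ar*-3-oxo-3,6-dihydro-2H-pyran-6-yl acetate, both C6 anomers | CC(=O)OC1C=CC(=O)[C@H](c2ccc(O[Si](C)(C)C(C)(C)C)cc2)O1 | intermediate
7 | tert-butyl[4-(2-bromoethyl)phenoxy]dimethylsilane | BrCCc1ccc(O[Si](C)(C)C(C)(C)C)cc1 | starting material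
8 | [2-(Ar*)ethyl]magnesium bromide | Br[Mg]CCc1ccc(O[Si](C)(C)C(C)(C)C)cc1 | intermediate (not isolated)
9 | bis[2-(Ar*)ethyl]zinc | CC(C)(C)[Si](C)(C)Oc1ccc(CC[Zn]CCc2ccc(O[Si](C)(C)C(C)(C)C)cc2)cc1 | intermediate (not isolated)
10 | (2S,6S)-2-Ar*-6-(2-Ar*-ethyl)-2H-pyran-3(6H)-one (2,6-trans) | O=C1C=C[C@H](CCc2ccc(O[Si](C)(C)C(C)(C)C)cc2)O[C@H]1c1ccc(O[Si](C)(C)C(C)(C)C)cc1 | intermediate
11 | 1-(2,4-dihydroxy-6-methoxyphenyl)ethan-1-one | COc1cc(O)cc(O)c1C(C)=O | starting material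
12 | triethyl{[(2S,6S)-2-Ar*-6-(2-Ar*-ethyl)-5,6-dihydro-2H-pyran-3-yl]oxy}silane | CC[Si](CC)(CC)OC1=CC[C@H](CCc2ccc(O[Si](C)(C)C(C)(C)C)cc2)O[C@H]1c1ccc(O[Si](C)(C)C(C)(C)C)cc1 | intermediate (not isolated)
13 | enolonium: acetoxy(phenyl)iodanyl enolate of the same (2S,6S)-5,6-dihydro-2H-pyran-3-ol | CC(=O)O[I](c1ccccc1)OC1=CC[C@H](CCc2ccc(O[Si](C)(C)C(C)(C)C)cc2)O[C@H]1c1ccc(O[Si](C)(C)C(C)(C)C)cc1 | intermediate (not isolated)
14 | (2S,4S,6S)-4-(3-acetyl-2,6-dihydroxy-4-methoxyphenyl)-2-Ar*-6-(2-Ar*-ethyl)oxan-3-one | COc1cc(O)c([C@@H]2C[C@H](CCc3ccc(O[Si](C)(C)C(C)(C)C)cc3)O[C@@H](c3ccc(O[Si](C)(C)C(C)(C)C)cc3)C2=O)c(O)c1C(C)=O | intermediate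
15 | 1-{2,4-dihydroxy-3-[(2S,3S,4S,6S)-3-hydroxy-2-Ar*-6-(2-Ar*-ethyl)oxan-4-yl]-6-methoxyphenyl}ethan-1-one | COc1cc(O)c([C@@H]2C[C@H](CCc3ccc(O[Si](C)(C)C(C)(C)C)cc3)O[C@@H](c3ccc(O[Si](C)(C)C(C)(C)C)cc3)[C@H]2O)c(O)c1C(C)=O | intermediate
16 | 4-hydroxybenzaldehyde | O=Cc1ccc(O)cc1 | starting material
17 | 1-{2,4-dihydroxy-3-[(2S,3S,4S,6S)-3-hydroxy-2-(4-hydroxyphenyl)-6-[2-(4-hydroxyphenyl)ethyl]oxan-4-yl]-6-methoxyphenyl}ethan-1-one | COc1cc(O)c([C@@H]2C[C@H](CCc3ccc(O)cc3)O[C@@H](c3ccc(O)cc3)[C@H]2O)c(O)c1C(C)=O | intermediate (not isolated)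
18 | (2E)-1-{2,4-dihydroxy-3-[(2S,3S,4S,6S)-3-hydroxy-2-(4-hydroxyphenyl)-6-[2-(4-hydroxyphenyl)ethyl]oxan-4-yl]-6-methoxyphenyl}-3-(4-hydroxyphenyl)prop-2-en-1-one | COc1cc(O)c([C@@H]2C[C@H](CCc3ccc(O)cc3)O[C@@H](c3ccc(O)cc3)[C@H]2O)c(O)c1C(=O)/C=C/c1ccc(O)cc1 | target

**Totals**
Total steps: 6. Longest linear sequence: 6 (1 to 18).

**Three steps most likely to fail**

Step 4. The free phenols of 11 may be oxidised or O-alkylated by the trivalent-iodine enolate, the arene may react at its other free position, and the α-(2-hydroxyaryl) ketone can dehydrate to a benzofuran if BF3 is allowed to warm. The fallback sets out from 10 and comes back at 14; it swaps the oxidative Lewis-acid enolonium for a base-generated one. Silyl enol ether 12 is made from 10 as before and brominated with NBS (THF, −78 °C) to the α-bromo ketone F1. NH2OH·HCl/NaOAc (EtOH, 0 °C) converts it into the α-bromo oxime F2. Na2CO3 in CH2Cl2 at 0 °C in the presence of 11 eliminates HBr to the nitrosoalkene F3, which the phenoxide of 11 captures through its carbon between the two oxygens to give the α-aryl oxime F4. Buffered aqueous TiCl3/NH4OAc then cleaves the oxime to ketone 14.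

Step 3. A primary dialkylzinc may be too slow towards this electron-poor oxocarbenium ion or may reduce it by β-hydride transfer. The fallback sets out from 6 and comes back at 15; it uses an sp nucleophile and saturates the chain late. Commercial tert-butyl(4-ethynylphenoxy)dimethylsilane F5 is deprotonated with n-BuLi and transmetalated with ZnBr2 to the alkynylzinc bromide F6. F6 adds to the oxocarbenium ion from 6 (TMSOTf, CH2Cl2, −78 °C), again opposite the C2 aryl group, to give the 2,6-trans alkynyl enone F7. Conjugate hydrosilylation with [(Ph3P)CuH]6 (3 mol%)/PhMe2SiH at 0 °C, which should leave the internal alkyne alone, gives the silyl enol ether F8. F8 is oxidised as in step 4 to the enolonium F9 and trapped by 11 to give the alkynyl ketone F10. NaBH4/CeCl3·7H2O gives the alkynyl alcohol F11, and H2 over Pd/C (zerovalent palladium on carbon, EtOAc) saturates the alkyne to give 15.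

Step 6. The polyphenoxide enolate reacts slowly with the phenoxide of 16, and long exposure to strong base could open the 2-(4-oxidophenyl)oxane through a quinone methide and epimerise C2. The fallback sets out from 10 and comes back at 18; it builds the chalcone before the coupling so that no strong base meets the assembled oxane. Compounds 11 and 16 are condensed first (KOH, EtOH) to helichrysetin F12. Enolonium 13, generated from 10 as in step 4, is trapped by F12 at the same ring-A carbon to give the chalcone ketone F13. NaBH4/CeCl3·7H2O at −78 °C reduces only the saturated ring ketone to give the bis-silyl ether F14, and Bu4NF/AcOH in THF at 0 °C removes the two silyl groups to give 18.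

**Further compounds**
F1 | step 4 | (2S,6S)-4-bromo-2-Ar*-6-(2-Ar*-ethyl)oxan-3-one (C4 epimers) | O=C1C(Br)C[C@H](CCc2ccc(O[Si](C)(C)C(C)(C)C)cc2)O[C@H]1c1ccc(O[Si](C)(C)C(C)(C)C)cc1
F2 | step 4 | oxime of (2S,6S)-4-bromo-2-Ar*-6-(2-Ar*-ethyl)oxan-3-one | ON=C1C(Br)C[C@H](CCc2ccc(O[Si](C)(C)C(C)(C)C)cc2)O[C@H]1c1ccc(O[Si](C)(C)C(C)(C)C)cc1
F3 | step 4 | (2S,6S)-3-nitroso-2-Ar*-6-(2-Ar*-ethyl)-5,6-dihydro-2H-pyran (nitrosoalkene) | O=NC1=CC[C@H](CCc2ccc(O[Si](C)(C)C(C)(C)C)cc2)O[C@H]1c1ccc(O[Si](C)(C)C(C)(C)C)cc1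
F4 | step 4 | oxime of (2S,4S,6S)-4-(3-acetyl-2,6-dihydroxy-4-methoxyphenyl)-2-Ar*-6-(2-Ar*-ethyl)oxan-3-one | COc1cc(O)c([C@@H]2C[C@H](CCc3ccc(O[Si](C)(C)C(C)(C)C)cc3)O[C@@H](c3ccc(O[Si](C)(C)C(C)(C)C)cc3)C2=NO)c(O)c1C(C)=O
F5 | step 3 | tert-butyl(4-ethynylphenoxy)dimethylsilane (bought) | C#Cc1ccc(O[Si](C)(C)C(C)(C)C)cc1
F6 | step 3 | [(Ar*)ethynyl]zinc bromide | Br[Zn]C#Cc1ccc(O[Si](C)(C)C(C)(C)C)cc1
F7 | step 3 | (2S,6R)-2-Ar*-6-[(Ar*)ethynyl]-2H-pyran-3(6H)-one (2,6-trans) | O=C1C=C[C@H](C#Cc2ccc(O[Si](C)(C)C(C)(C)C)cc2)O[C@H]1c1ccc(O[Si](C)(C)C(C)(C)C)cc1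
F8 | step 3 | dimethyl(phenyl)silyl enol ether of the 4,5-dihydro form of F7 | C[Si](C)(c1ccccc1)OC1=CC[C@H](C#Cc2ccc(O[Si](C)(C)C(C)(C)C)cc2)O[C@H]1c1ccc(O[Si](C)(C)C(C)(C)C)cc1
F9 | step 3 | acetoxy(phenyl)iodanyl enolate (enolonium) of the alkynyl series | CC(=O)O[I](c1ccccc1)OC1=CC[C@H](C#Cc2ccc(O[Si](C)(C)C(C)(C)C)cc2)O[C@H]1c1ccc(O[Si](C)(C)C(C)(C)C)cc1
F10 | step 3 | (2S,4S,6R)-4-(3-acetyl-2,6-dihydroxy-4-methoxyphenyl)-2-Ar*-6-[(Ar*)ethynyl]oxan-3-one | COc1cc(O)c([C@@H]2C[C@H](C#Cc3ccc(O[Si](C)(C)C(C)(C)C)cc3)O[C@@H](c3ccc(O[Si](C)(C)C(C)(C)C)cc3)C2=O)c(O)c1C(C)=O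
F11 | step 3 | 1-{2,4-dihydroxy-3-[(2S,3S,4S,6R)-3-hydroxy-2-Ar*-6-[(Ar*)ethynyl]oxan-4-yl]-6-methoxyphenyl}ethan-1-one | COc1cc(O)c([C@@H]2C[C@H](C#Cc3ccc(O[Si](C)(C)C(C)(C)C)cc3)O[C@@H](c3ccc(O[Si](C)(C)C(C)(C)C)cc3)[C@H]2O)c(O)c1C(C)=O
F12 | step 6 | helichrysetin, (2E)-1-(2,4-dihydroxy-6-methoxyphenyl)-3-(4-hydroxyphenyl)prop-2-en-1-one | COc1cc(O)cc(O)c1C(=O)/C=C/c1ccc(O)cc1
F13 | step 6 | (2S,4S,6S)-4-{2,6-dihydroxy-3-[(2E)-3-(4-hydroxyphenyl)prop-2-enoyl]-4-methoxyphenyl}-2-Ar*-6-(2-Ar*-ethyl)oxan-3-one | COc1cc(O)c([C@@H]2C[C@H](CCc3ccc(O[Si](C)(C)C(C)(C)C)cc3)O[C@@H](c3ccc(O[Si](C)(C)C(C)(C)C)cc3)C2=O)c(O)c1C(=O)/C=C/c1ccc(O)cc1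
F14 | step 6 | bis(tert-butyldimethylsilyl) ether of 18 at the two oxane-side phenols | COc1cc(O)c([C@@H]2C[C@H](CCc3ccc(O[Si](C)(C)C(C)(C)C)cc3)O[C@@H](c3ccc(O[Si](C)(C)C(C)(C)C)cc3)[C@H]2O)c(O)c1C(=O)/C=C/c1ccc(O)cc1
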